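**Retrosynthetic overview**

1. (+)-Isolariciresinol ⇒ open-chain (−)-secoisolariciresinol. The only ring to be built, carbocycle B, is closed last: one guaiacyl unit is dehydrogenated to its p-quinone methide and the other guaiacyl ring captures it (the lariciresinol → isolariciresinol closure, started from a plain benzylic CH2).
2. (−)-Secoisolariciresinol ⇒ C2-symmetric (2R,3R)-bis-imide by one global hydride reduction (auxiliaries and phenol esters leave together).
3. Bis-imide ⇒ two molecules of one chiral N-acyloxazolidinone by oxidative 8–8′ enolate homocoupling (both stereocentres set in one C–C bond formation).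
4. N-Acyloxazolidinone ⇒ dihydroferulic acid + (S)-4-isopropyloxazolidin-2-one, with the phenol masked as its pivalate in the same operation.
5. Ring order: the tetrahydrofuran of lariciresinol forms transiently and reopens, then ring B closes; rings A and C are the two guaiacyl rings of the starting acid.

Assumption: the target is taken exactly as the SMILES shows, the all-trans (1S,2R,3R) isomer; lignan numbering (C7 benzylic, C8 methine, C9 CH2OH, primed for the second C6C3 unit) is used for the open-chain compounds.

**Route**

Step 1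
Reactants: 1 3-(4-hydroxy-3-methoxyphenyl)propanoic acid (dihydroferulic acid); 2 (S)-4-isopropyloxazolidin-2-one
Product: 4 (S)-4-isopropyl-3-[3-(3-methoxy-4-pivaloyloxyphenyl)propanoyl]oxazolidin-2-one, via mixed anhydride 3 (not isolated)
Conditions: PivCl (2.2 equiv), Et3N (3.5 equiv), DMAP (5 mol%), THF, −20 → 0 °C (1 added slowly); then LiCl (1.2 equiv), 2 (1.2 equiv), rt
Reagents that add atoms: pivaloyl chloride, CC(C)(C)C(Cl)=O
Why: Excess pivaloyl chloride acylates the carboxylate (to the pivalic mixed anhydride) and the phenol (to the aryl pivalate) in one operation, and the LiCl-activated oxazolidinone then attacks the less hindered carbonyl of the anhydride (mixed-anhydride N-acylation of an Evans auxiliary), so the phenol protection costs no separate step and no stereocentre is formed.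

Step 2
Reactants: 4 (two molecules)
Product: 6 (2R,3R)-2,3-bis(3-methoxy-4-pivaloyloxybenzyl)-1,4-bis[(S)-4-isopropyl-2-oxooxazolidin-3-yl]butane-1,4-dione, via lithium enolate 5 (not isolated)
Conditions: LiN(i-Pr)2 (1.05 equiv), THF, −78 °C, 45 min; PhI(OAc)2 (0.55 equiv), −78 → 0 °C
Reagents that add atoms: none
Why: Oxidative homocoupling of the chelated lithium (Z)-enolate of an Evans imide (hypervalent-iodine-mediated enolate dimerisation, the laboratory counterpart of oxidative 8–8′ coupling), in which each α-carbon forms the C8–C8′ bond on the face opposite the isopropyl group of its own auxiliary (the face used in Evans alkylations), giving the C2-symmetric (R,R) dimer as major isomer, with the minor (R,S) and (S,S) isomers removed by chromatography and crystallisation.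

Step 3
Reactants: 6
Product: 7 (−)-secoisolariciresinol [(2R,3R)-2,3-bis(4-hydroxy-3-methoxybenzyl)butane-1,4-diol]
Conditions: LiAlH4 (5 equiv), THF, 0 °C → rt; aq. potassium sodium tartrate, pH 5–6
Reagents that add atoms: none
Why: Hydride reduction cleaves both exocyclic imide carbonyls to primary alcohols with release of the auxiliary and at the same time reduces off both aryl pivalates (reductive auxiliary removal and ester cleavage), and reduction outpaces enolisation so both α-stereocentres are retained.

Step 4
Reactants: 7
Product: 10 (+)-isolariciresinol, via quinone methide 8 (not isolated), via (+)-lariciresinol 9 (not isolated)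
Conditions: DDQ (0.9 equiv, added over 1 h), CSA (10 mol%), MeCN (0.02 M), 0 °C → rt
Reagents that add atoms: none
Why: Proposed new method: DDQ dehydrogenates one p-alkylguaiacol unit of C2-symmetric 7 (either unit gives the same product) to p-quinone methide 8, the C9′ hydroxyl adds reversibly to C7 to give lariciresinol 9, and under the sulfonic acid the common benzylic cation is captured irreversibly by C6′ of the second guaiacyl ring (para to its methoxy group) in a six-ring Friedel–Crafts closure through a chair-like transition state with the aryl and both CH2OH groups equatorial, which sets C7 (tetralin C1, S) trans to C8 while C8 and C8′ are untouched; the closest known reaction types are the DDQ/acid oxidative cyclisation of 4-hydroxybenzyl-substituted dibenzylbutyrolactones to aryltetralins and the acid isomerisation of lariciresinol to isolariciresinol.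

**Compound list**

1 | 3-(4-hydroxy-3-methoxyphenyl)propanoic acid (dihydroferulic acid) | COc1cc(CCC(=O)O)ccc1O | starting material
2 | (S)-4-isopropyloxazolidin-2-one | CC(C)[C@H]1COC(=O)N1 | starting material
3 | 3-(3-methoxy-4-pivaloyloxyphenyl)propanoic pivalic anhydride (mixed anhydride) | COc1cc(CCC(=O)OC(=O)C(C)(C)C)ccc1OC(=O)C(C)(C)C | intermediate
4 | (S)-4-isopropyl-3-[3-(3-methoxy-4-pivaloyloxyphenyl)propanoyl]oxazolidin-2-one | COc1cc(CCC(=O)N2[C@@H](C(C)C)COC2=O)ccc1OC(=O)C(C)(C)C | intermediate
5 | lithium (Z)-enolate of 4 | COc1cc(C/C=C(\[O-])N2[C@@H](C(C)C)COC2=O)ccc1OC(=O)C(C)(C)C.[Li+] | intermediate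
6 | (2R,3R)-2,3-bis(3-methoxy-4-pivaloyloxybenzyl)-1,4-bis[(S)-4-isopropyl-2-oxooxazolidin-3-yl]butane-1,4-dione | CC(C)[C@H]1COC(=O)N1C(=O)[C@H](Cc2ccc(OC(=O)C(C)(C)C)c(OC)c2)[C@@H](Cc2ccc(OC(=O)C(C)(C)C)c(OC)c2)C(=O)N1C(=O)OC[C@@H]1C(C)C | intermediate
7 | (−)-secoisolariciresinol, (2R,3R)-2,3-bis(4-hydroxy-3-methoxybenzyl)butane-1,4-diol | COc1cc(C[C@@H](CO)[C@H](CO)Cc2ccc(O)c(OC)c2)ccc1O | intermediate
8 | p-quinone methide of 7 (one guaiacyl unit oxidised at C7; C8 and C8′ as in 7; exocyclic alkene geometry not defined) | COC1=CC(=C[C@@H](CO)[C@H](CO)Cc2ccc(O)c(OC)c2)C=CC1=O | intermediate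
9 | (+)-lariciresinol, (2S,3R,4R)-2-(4-hydroxy-3-methoxyphenyl)-4-(4-hydroxy-3-methoxybenzyl)-3-(hydroxymethyl)tetrahydrofuran | COc1cc(C[C@H]2CO[C@H](c3ccc(O)c(OC)c3)[C@H]2CO)ccc1O | intermediate
10 | (+)-isolariciresinol, (1S,2R,3R)-7-hydroxy-1-(4-hydroxy-3-methoxyphenyl)-6-methoxy-1,2,3,4-tetrahydronaphthalene-2,3-dimethanol (all-trans) | COc1cc([C@H]2c3cc(O)c(OC)cc3C[C@@H](CO)[C@@H]2CO)ccc1O | target

**Step count and risks**

Total step count: 4. Longest linear sequence: 4 steps (1 → 4 → 6 → 7 → 10).

Most likely to fail, in this order: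

Step 4 (oxidative cyclisation). Product 10 is itself a p-alkylguaiacol, so over-oxidation competes; this is why DDQ is kept at 0.9 equiv and unreacted 7 is recycled. Quinone methide 8 may also tautomerise to the C7=C8 styrene and lose the C8 centre, or an oxygen adduct may fail to revert. The fallback sets out from 7 and comes back at 10. The 1,4-diol is first tied up with 2,2-dimethoxypropane and PPTS in acetone as the seven-membered isopropylidene acetal, secoisolariciresinol acetonide F1. DDQ (1.0 equiv) in CH2Cl2 at −20 °C then gives the quinone methide acetonide F2, which has no internal oxygen nucleophile and no route to furan or furofuran products. BF3·OEt2 at −60 °C leaves only the six-ring Friedel–Crafts closure, giving isolariciresinol acetonide F3. 80% aq. AcOH at rt removes the acetal and delivers 10.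

Step 2 (enolate homocoupling). The risks are an imperfect diastereomer ratio, attack of the enolate on the aryl pivalate, and α-acetoxylation by the iodane. The fallback sets out from 1 and comes back at 7; it also bypasses step 1. Compound 1 is O-benzylated (BnBr, KOH, aq. EtOH, reflux, then acid; any benzyl ester is saponified in the same pot) to 3-(4-benzyloxy-3-methoxyphenyl)propanoic acid F4. DCC and catalytic DMAP in CH2Cl2 couple it with 2 to the benzyl-protected imide F5. LiN(i-Pr)2 at −78 °C gives its lithium enolate F6, which is dimerised in a single-electron manifold with copper bis(2-ethylhexanoate) (a divalent copper carboxylate) to the benzyl-protected (R,R)-dimer F7. LiBH4 with MeOH (2 equiv) in THF at 0 °C reduces off the auxiliaries to di-O-benzylsecoisolariciresinol F8. Hydrogenolysis (H2, 10% Pd/C, EtOAc–EtOH) then gives 7. This trades two extra steps for ether protection that is inert to enolates.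

Step 3 (global reduction). The hindered, α-branched bis-imide may suffer hydride attack at the ring carbonyl of the auxiliary, giving amide and amine by-products instead of the diol. The fallback sets out from 6 and comes back at 7. LiOH/H2O2 in THF–H2O at 0 °C hydrolyses the exocyclic imide carbonyls selectively and also cleaves the aryl pivalates, giving (2R,3R)-2,3-bis(4-hydroxy-3-methoxybenzyl)succinic acid F9 with recovery of the auxiliary. BH3·THF (excess, 0 °C → rt, MeOH quench) then reduces the two carboxylic acids to 7.

**Further compounds**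

F1 | step 4 | secoisolariciresinol acetonide, (5R,6R)-5,6-bis(4-hydroxy-3-methoxybenzyl)-2,2-dimethyl-1,3-dioxepane | COc1cc(C[C@H]2COC(C)(C)OC[C@@H]2Cc3ccc(O)c(OC)c3)ccc1O
F2 | step 4 | quinone methide acetonide (p-quinone methide of F1 at C7) | COC1=CC(=C[C@H]2COC(C)(C)OC[C@@H]2Cc3ccc(O)c(OC)c3)C=CC1=O
F3 | step 4 | isolariciresinol acetonide (isopropylidene acetal of the two CH2OH groups of 10) | COc1cc([C@H]2c3cc(O)c(OC)cc3C[C@H]4COC(C)(C)OC[C@H]24)ccc1O
F4 | step 2 | 3-(4-benzyloxy-3-methoxyphenyl)propanoic acid | COc1cc(CCC(=O)O)ccc1OCc1ccccc1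
F5 | step 2 | benzyl-protected imide, (S)-3-[3-(4-benzyloxy-3-methoxyphenyl)propanoyl]-4-isopropyloxazolidin-2-one | COc1cc(CCC(=O)N2[C@@H](C(C)C)COC2=O)ccc1OCc1ccccc1
F6 | step 2 | lithium (Z)-enolate of F5 | COc1cc(C/C=C(\[O-])N2[C@@H](C(C)C)COC2=O)ccc1OCc1ccccc1.[Li+]
F7 | step 2 | benzyl-protected (R,R)-dimer, (2R,3R)-2,3-bis(4-benzyloxy-3-methoxybenzyl)-1,4-bis[(S)-4-isopropyl-2-oxooxazolidin-3-yl]butane-1,4-dione | CC(C)[C@H]1COC(=O)N1C(=O)[C@H](Cc2ccc(OCc3ccccc3)c(OC)c2)[C@@H](Cc2ccc(OCc3ccccc3)c(OC)c2)C(=O)N1C(=O)OC[C@@H]1C(C)C
F8 | step 2 | di-O-benzylsecoisolariciresinol, (2R,3R)-2,3-bis(4-benzyloxy-3-methoxybenzyl)butane-1,4-diol | COc1cc(C[C@@H](CO)[C@H](CO)Cc2ccc(OCc3ccccc3)c(OC)c2)ccc1OCc1ccccc1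
F9 | step 3 | (2R,3R)-2,3-bis(4-hydroxy-3-methoxybenzyl)succinic acid | COc1cc(C[C@@H](C(=O)O)[C@H](C(=O)O)Cc2ccc(O)c(OC)c2)ccc1O
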